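A direct plan would brominate 2,4,6-trihydroxybenzaldehyde A1, exchange the bromine for methoxide with NaOMe and CuBr to give 2,4,6-trihydroxy-3-methoxybenzaldehyde A2, then prenylate the 4-OH and tosylate one ortho OH to reach the tosyloxy aldehyde A3.
A3 and 4-hydroxy-3-methoxyphenylglyoxal hydrate A4 would then be joined by a carbene-catalysed crossed benzoin that cyclodehydrates to the 5-O-tosyl flavonol A5, and hydroxide would free the target.
Weak step, the copper-mediated methoxylation: a free bromotrihydroxybenzaldehyde in hot excess methoxide risks protodebromination and deformylation, and four steps would only decorate a bought benzene ring.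
Weak step, the mono-tosylation: it must tell apart two hydroxyls that both flank the formyl group, and this small steric bias alone would decide between the 8-methoxy and the 6-methoxy flavone.
Weak step, the benzoin/cyclisation cascade with hot hydroxide detosylation: an untested cascade and a base-sensitive flavonol would meet on the fully decorated prenyl ether, the most precious material.

**Plan of the new route**
Ring A is cut, not ring C: the C4a–C5 bond (6π-electrocyclisation of a dienylketene) and the C8–C8a bond (carbonyl addition). This leaves a 2-aryl-3-silyloxy-4-pyranone (rings B and C) and prenyl semisquarate.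
Enabling feature: C5(O)–C6(H)–C7(O-prenyl)–C8(O) of ring A are the four carbons of a 3-alkoxycyclobutene-1,2-dione; C8a is the α-oxygen C–H of a 4-pyranone (metalation site) and C4a is its free neighbouring CH (closure site).
Order of rings: B is bought, C comes from pyromeconic acid and is arylated at C2, A is formed last by heating the cyclobutenone adduct.
The ketene carbon becomes the free 5-OH, the methylated carbinol becomes 8-OMe and the squarate ester oxygen becomes the 7-O-prenyl ether, so no bromine/methoxide exchange is needed.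
Because the O1–C8a bond exists before ring A, no choice between two hydroxyls arises and the 6-methoxy isomer cannot form; the last step is a buffered desilylation, not a cascade.

Key step: step 10

Remark: pyromeconic acid (3-hydroxy-4H-pyran-4-one), 2-methoxy-4-(pinacolboryl)phenol and diisopropyl squarate are taken as catalogue compounds; the target is achiral.

Step 1
Reactants: 1 3-hydroxy-4H-pyran-4-one (pyromeconic acid)
Product: 2 2-bromo-3-hydroxy-4H-pyran-4-one
Conditions: NBS (1.02 equiv), MeCN, 0 °C to rt, dark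
Reagents that add atoms: N-bromosuccinimide, O=C1CCC(=O)N1Br
Why: Electrophilic bromination of the enol at C2, the carbon ortho to the hydroxyl and next to the ring oxygen, where 3-hydroxy-4-pyranones undergo halogenation, Mannich and aldol substitution; one equivalent at low temperature should stop at the monobromide.

Step 2
Reactants: 2 2-bromo-3-hydroxy-4H-pyran-4-one
Product: 3 2-bromo-3-(triisopropylsilyloxy)-4H-pyran-4-one
Conditions: TIPSOTf (1.2 equiv), 2,6-lutidine (1.5 equiv), CH2Cl2, 0 °C to rt
Reagents that add atoms: triisopropylsilyl trifluoromethanesulfonate, CC(C)[Si](OS(=O)(=O)C(F)(F)F)(C(C)C)C(C)C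
Why: O-silylation of the acidic, hindered enolic hydroxyl with a silyl triflate and a hindered base; the triisopropylsilyl group is chosen because it should survive cross-coupling, amide base and 105 °C and is later removed by fluoride without touching a prenyl ether.

Step 3
Reactants: 4 2-methoxy-4-(4,4,5,5-tetramethyl-1,3,2-dioxaborolan-2-yl)phenol
Product: 5 triisopropyl[2-methoxy-4-(4,4,5,5-tetramethyl-1,3,2-dioxaborolan-2-yl)phenoxy]silane
Conditions: TIPSCl (1.2 equiv), imidazole (2.0 equiv), DMF, rt
Reagents that add atoms: chlorotriisopropylsilane, CC(C)[Si](Cl)(C(C)C)C(C)C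
Why: Standard silylation of a phenol, which puts the same fluoride-labile group on the future 4'-oxygen.

Step 4
Reactants: 3 2-bromo-3-(triisopropylsilyloxy)-4H-pyran-4-one; 5 triisopropyl[2-methoxy-4-(4,4,5,5-tetramethyl-1,3,2-dioxaborolan-2-yl)phenoxy]silane
Product: 6 2-[3-methoxy-4-(triisopropylsilyloxy)phenyl]-3-(triisopropylsilyloxy)-4H-pyran-4-one
Conditions: Pd(OAc)2 (3 mol %), 2-dicyclohexylphosphino-2',6'-dimethoxybiphenyl (6 mol %), K3PO4 (2 equiv), toluene/H2O 10:1, 60 °C, argon
Reagents that add atoms: none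
Why: Suzuki–Miyaura coupling; the C2–Br bond is a vinylogous acyl bromide that should undergo oxidative addition to zerovalent palladium readily, the biaryl dialkylphosphine copes with the ortho silyloxy group, and a weak base in a toluene-rich two-phase medium should leave both silyl ethers intact.

Step 5
Reactants: 7 3,4-diisopropoxycyclobut-3-ene-1,2-dione (diisopropyl squarate)
Product: 9 3-isopropoxycyclobut-3-ene-1,2-dione, via reduction carbinol 8 (not isolated)
Conditions: LiAlH(OtBu)3 (1.05 equiv), THF, −78 to 0 °C; then cold 6 M HCl/CH2Cl2, rt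
Reagents that add atoms: none
Why: Mono-reduction of one vinylogous ester carbonyl by the hindered alkoxyaluminium hydride, then acid-promoted 1,3-carbonyl transposition with loss of isopropanol through an oxocarbenium ion, the established entry to 3-alkoxycyclobutenediones; the stereocentre of 8 is lost.

Step 6
Reactants: 9 3-isopropoxycyclobut-3-ene-1,2-dione
Product: 10 3-hydroxycyclobut-3-ene-1,2-dione (semisquaric acid)
Conditions: 2 M aq HCl, THF, 40 °C; evaporate, dry by toluene azeotrope
Reagents that add atoms: water, O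
Why: Acid hydrolysis of the vinylogous ester by addition–elimination of water at C3 should give the strong vinylogous acid, which is isolated simply by evaporation.

Step 7
Reactants: 10 3-hydroxycyclobut-3-ene-1,2-dione
Product: 12 3-(3-methylbut-2-enyloxy)cyclobut-3-ene-1,2-dione (prenyl semisquarate), via silver semisquarate 11 (not isolated)
Conditions: Ag2O (0.55 equiv), 4 Å molecular sieves, MeCN, rt, dark; then prenyl bromide (1.1 equiv), 0 °C to rt; filter through Celite, use without chromatography on acidic media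
Reagents that add atoms: prenyl bromide (1-bromo-3-methylbut-2-ene), CC(C)=CCBr
Why: O-alkylation of the silver salt of a strong vinylogous acid with an allylic bromide, the silver-salt route to squaric esters; the anion is symmetric so either oxygen gives the same ester, silver assistance favours O- over C-alkylation, and the neutral medium avoids acid that would ionise the prenyl ester.

Step 8
Reactants: 6 2-[3-methoxy-4-(triisopropylsilyloxy)phenyl]-3-(triisopropylsilyloxy)-4H-pyran-4-one; 12 3-(3-methylbut-2-enyloxy)cyclobut-3-ene-1,2-dione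
Product: 14 4-hydroxy-4-{6-[3-methoxy-4-(triisopropylsilyloxy)phenyl]-4-oxo-5-(triisopropylsilyloxy)-4H-pyran-2-yl}-3-(3-methylbut-2-enyloxy)cyclobut-2-en-1-one (racemic), via pyranonylmagnesium chloride 13 (not isolated)
Conditions: TMPMgCl·LiCl (1.15 equiv), THF, −40 °C, 30 min; LaCl3·2LiCl (1.0 equiv), −78 °C; 12 (1.2 equiv), −78 °C, 1 h; sat. aq NH4Cl
Reagents that add atoms: none
Why: Deprotonative magnesiation at C6–H, the sp2 C–H next to the ring oxygen and the only such position left (the site at which chromones and 4-pyranones are metalated by hindered amide bases), then 1,2-addition to the carbonyl of 12 that is not part of the vinylogous ester, as in the first stage of squarate-based ring expansions; LaCl3·2LiCl should suppress conjugate addition to the enedione of 12, and the new carbinol stereocentre forms racemic and is destroyed in step 10.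

Step 9
Reactants: 14 4-hydroxy-4-{6-[3-methoxy-4-(triisopropylsilyloxy)phenyl]-4-oxo-5-(triisopropylsilyloxy)-4H-pyran-2-yl}-3-(3-methylbut-2-enyloxy)cyclobut-2-en-1-one
Product: 15 4-methoxy-4-{6-[3-methoxy-4-(triisopropylsilyloxy)phenyl]-4-oxo-5-(triisopropylsilyloxy)-4H-pyran-2-yl}-3-(3-methylbut-2-enyloxy)cyclobut-2-en-1-one (racemic)
Conditions: MeI (10 equiv), Ag2O (2.5 equiv), 4 Å molecular sieves, MeCN, rt, dark
Reagents that add atoms: iodomethane, CI
Why: Purdie methylation of the tertiary carbinol under non-basic conditions, the usual way to cap 4-hydroxycyclobutenones before ring expansion; it fixes the methyl on the future 8-oxygen while the future 5-oxygen is still a carbonyl, so the two oxygens never have to be told apart as phenols.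

Step 10
Reactants: 15 4-methoxy-4-{6-[3-methoxy-4-(triisopropylsilyloxy)phenyl]-4-oxo-5-(triisopropylsilyloxy)-4H-pyran-2-yl}-3-(3-methylbut-2-enyloxy)cyclobut-2-en-1-one
Product: 18 5-hydroxy-8-methoxy-2-[3-methoxy-4-(triisopropylsilyloxy)phenyl]-7-(3-methylbut-2-enyloxy)-3-(triisopropylsilyloxy)-4H-chromen-4-one, via dienylketene 16 (not isolated), via cyclohexadienone tautomer 17 (not isolated)
Conditions: degassed toluene (0.01 M), 105 °C, argon, 2–4 h
Reagents that add atoms: none
Why: Heating opens the cyclobutenone by conrotatory 4π-electrocyclic cleavage of the C1–C4 bond, and the methoxy donor at C4 rotates outward (torquoselectivity), so the pyranonyl group ends up cis to the ketene in dienylketene 16. A disrotatory 6π-electrocyclisation then joins the ketene carbon to C5 of the pyranone (future C4a) and closes the six-membered ring A as cyclohexadienone 17, whose C4a–H lies between two carbonyls and shifts to oxygen at once, giving the chelated 5-OH phenol irreversibly. The closest known reaction type is the thermal ring expansion of 4-aryl-, 4-heteroaryl- and 4-alkenyl-4-alkoxycyclobutenones to regiospecifically mono-protected hydroquinones (Moore rearrangement). No stereocentre remains, since the carbinol carbon of 15 becomes sp2 C8 and the C4a centre of 17 is lost on enolisation. The step needs closure at one site only, which the substrate secures because C6 of the pyranone has a single carbon neighbour (C5, the other neighbour being O1), so 5-OH, 7-O-prenyl and 8-OMe are placed by connectivity. It also needs ring opening to outrun the [3,3] shift of the prenyl enol ether, which the donor-accelerated opening at 105 °C in a non-polar solvent should do, as aliphatic Claisen shifts of this kind and the aromatic Claisen shift of the product need higher temperatures.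

Step 11
Reactants: 18 5-hydroxy-8-methoxy-2-[3-methoxy-4-(triisopropylsilyloxy)phenyl]-7-(3-methylbut-2-enyloxy)-3-(triisopropylsilyloxy)-4H-chromen-4-one
Product: 19 3,5-dihydroxy-2-(4-hydroxy-3-methoxyphenyl)-8-methoxy-7-(3-methylbut-2-enyloxy)-4H-chromen-4-one (target)
Conditions: Bu4NF (2.4 equiv), AcOH (2.6 equiv), THF, 0 °C to rt, argon
Reagents that add atoms: none
Why: Fluoride cleavage of the aryl and enol silyl ethers, buffered with acetic acid so that the flavonol is not exposed to base and air; the prenyl ether and both methyl ethers are inert to fluoride.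

**Compound list**
1 | 3-hydroxy-4H-pyran-4-one (pyromeconic acid) | O=c1ccocc1O | starting material
2 | 2-bromo-3-hydroxy-4H-pyran-4-one | O=c1ccoc(Br)c1O | intermediate
3 | 2-bromo-3-(triisopropylsilyloxy)-4H-pyran-4-one | O=c1ccoc(Br)c1O[Si](C(C)C)(C(C)C)C(C)C | intermediate
4 | 2-methoxy-4-(4,4,5,5-tetramethyl-1,3,2-dioxaborolan-2-yl)phenol | COc1cc(B2OC(C)(C)C(C)(C)O2)ccc1O | starting material
5 | triisopropyl[2-methoxy-4-(4,4,5,5-tetramethyl-1,3,2-dioxaborolan-2-yl)phenoxy]silane | COc1cc(B2OC(C)(C)C(C)(C)O2)ccc1O[Si](C(C)C)(C(C)C)C(C)C | intermediate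
6 | 2-[3-methoxy-4-(triisopropylsilyloxy)phenyl]-3-(triisopropylsilyloxy)-4H-pyran-4-one | O=c1ccoc(-c2ccc(O[Si](C(C)C)(C(C)C)C(C)C)c(OC)c2)c1O[Si](C(C)C)(C(C)C)C(C)C | intermediate
7 | 3,4-diisopropoxycyclobut-3-ene-1,2-dione (diisopropyl squarate) | CC(C)OC1=C(OC(C)C)C(=O)C1=O | starting material
8 | 4-hydroxy-2,3-diisopropoxycyclobut-2-en-1-one (racemic, not isolated) | CC(C)OC1=C(OC(C)C)C(O)C1=O | intermediate
9 | 3-isopropoxycyclobut-3-ene-1,2-dione | CC(C)OC1=CC(=O)C1=O | intermediate
10 | 3-hydroxycyclobut-3-ene-1,2-dione (semisquaric acid) | OC1=CC(=O)C1=O | intermediate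
11 | silver 3,4-dioxocyclobut-1-en-1-olate (not isolated) | [Ag+].[O-]C1=CC(=O)C1=O | intermediate
12 | 3-(3-methylbut-2-enyloxy)cyclobut-3-ene-1,2-dione (prenyl semisquarate) | CC(C)=CCOC1=CC(=O)C1=O | intermediate
13 | {6-[3-methoxy-4-(triisopropylsilyloxy)phenyl]-4-oxo-5-(triisopropylsilyloxy)-4H-pyran-2-yl}magnesium chloride (not isolated) | Cl[Mg]c1cc(=O)c(O[Si](C(C)C)(C(C)C)C(C)C)c(-c2ccc(O[Si](C(C)C)(C(C)C)C(C)C)c(OC)c2)o1 | intermediate
14 | 4-hydroxy-4-{6-[3-methoxy-4-(triisopropylsilyloxy)phenyl]-4-oxo-5-(triisopropylsilyloxy)-4H-pyran-2-yl}-3-(3-methylbut-2-enyloxy)cyclobut-2-en-1-one (racemic) | CC(C)=CCOC1=CC(=O)C1(O)c1cc(=O)c(O[Si](C(C)C)(C(C)C)C(C)C)c(-c2ccc(O[Si](C(C)C)(C(C)C)C(C)C)c(OC)c2)o1 | intermediate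
15 | 4-methoxy-4-{6-[3-methoxy-4-(triisopropylsilyloxy)phenyl]-4-oxo-5-(triisopropylsilyloxy)-4H-pyran-2-yl}-3-(3-methylbut-2-enyloxy)cyclobut-2-en-1-one (racemic) | CC(C)=CCOC1=CC(=O)C1(OC)c1cc(=O)c(O[Si](C(C)C)(C(C)C)C(C)C)c(-c2ccc(O[Si](C(C)C)(C(C)C)C(C)C)c(OC)c2)o1 | intermediate
16 | 2-[(1Z)-1-methoxy-2-(3-methylbut-2-enyloxy)-4-oxobuta-1,3-dien-1-yl]-6-[3-methoxy-4-(triisopropylsilyloxy)phenyl]-5-(triisopropylsilyloxy)-4H-pyran-4-one (dienylketene, not isolated) | O=C=C/C(OCC=C(C)C)=C(/OC)c1cc(=O)c(O[Si](C(C)C)(C(C)C)C(C)C)c(-c2ccc(O[Si](C(C)C)(C(C)C)C(C)C)c(OC)c2)o1 | intermediate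
17 | 8-methoxy-2-[3-methoxy-4-(triisopropylsilyloxy)phenyl]-7-(3-methylbut-2-enyloxy)-3-(triisopropylsilyloxy)-4aH-chromene-4,5-dione (racemic, not isolated) | COC1=C2OC(-c3ccc(O[Si](C(C)C)(C(C)C)C(C)C)c(OC)c3)=C(O[Si](C(C)C)(C(C)C)C(C)C)C(=O)C2C(=O)C=C1OCC=C(C)C | intermediate
18 | 5-hydroxy-8-methoxy-2-[3-methoxy-4-(triisopropylsilyloxy)phenyl]-7-(3-methylbut-2-enyloxy)-3-(triisopropylsilyloxy)-4H-chromen-4-one | COc1cc(-c2oc3c(OC)c(OCC=C(C)C)cc(O)c3c(=O)c2O[Si](C(C)C)(C(C)C)C(C)C)ccc1O[Si](C(C)C)(C(C)C)C(C)C | intermediate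
19 | 3,5-dihydroxy-2-(4-hydroxy-3-methoxyphenyl)-8-methoxy-7-(3-methylbut-2-enyloxy)-4H-chromen-4-one (achiral) | COc1cc(-c2oc3c(OC)c(OCC=C(C)C)cc(O)c3c(=O)c2O)ccc1O | target

**Step count and risks**
Total: 11 steps. Longest linear sequence: 7 steps (1 → 2 → 3 → 6 → 14 → 15 → 18 → 19; the squarate branch 7 → 9 → 10 → 12 → 14 is equally long).

The three steps most likely to fail:

Step 8. The amide base may deprotonate the carbon next to the carbonyl instead of the carbon next to the ring oxygen, which would open the ring. The metalated pyranone may also add to pyranone not yet metalated, or add in conjugate fashion to the semisquarate. The fallback sets out from 6 and comes back at 13. Compound 6 would be zincated with TMP2Zn·2MgCl2·2LiCl (THF, −30 °C), where the Lewis acid on the carbonyl oxygen steers metalation to the α-oxygen carbon. Iodine would then give the stable, purifiable 2-iodo-6-[3-methoxy-4-(triisopropylsilyloxy)phenyl]-5-(triisopropylsilyloxy)-4H-pyran-4-one F1, whose regiochemistry can be checked. Iodine–magnesium exchange with iPrMgCl·LiCl at −78 °C would regenerate 13 free of amine and of unmetalated 6, and the addition to 12 would follow as in the route.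

Step 10. A [3,3] shift or ionisation of the prenyl enol ether may compete with ring opening before the ketene forms. The fallback sets out from 10 (with 13 from 6) and comes back at 18. Silver-salt alkylation of 10 with benzyl bromide would give 3-(benzyloxy)cyclobut-3-ene-1,2-dione F2. Addition of 13 would give the benzyloxy carbinol F3, and MeI/Ag2O its methyl ether F4. Thermolysis, which can then be run up to 140 °C in xylene, would give 7-benzyloxy-5-hydroxy-8-methoxy-2-[3-methoxy-4-(triisopropylsilyloxy)phenyl]-3-(triisopropylsilyloxy)-4H-chromen-4-one F5. Hydrogenolysis over palladium on carbon (Pd/C, H2, EtOAc) would free the 5,7-dihydroxy compound F6. Prenyl bromide (1.05 equiv) with K2CO3 in acetone would then alkylate only the 7-OH, the 5-OH being hydrogen-bonded to the carbonyl, to give 18.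

Step 9. Etherification of the hindered tertiary carbinol may be slow, which would leave time for ring opening of the cyclobutenone or for methylation at the pyranone carbonyl oxygen. The fallback sets out from 14 and comes back at 18. The free carbinol 14 would be heated in degassed toluene at 105 °C, the original form of the ring expansion, to give the hydroquinone 5,8-dihydroxy-2-[3-methoxy-4-(triisopropylsilyloxy)phenyl]-7-(3-methylbut-2-enyloxy)-3-(triisopropylsilyloxy)-4H-chromen-4-one F7. Kept under argon, F7 would be methylated with MeI (1.05 equiv) and K2CO3 in acetone at the 8-OH only, the 5-OH being chelated, to give 18.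

**Further compounds**
F1 | step 8 | 2-iodo-6-[3-methoxy-4-(triisopropylsilyloxy)phenyl]-5-(triisopropylsilyloxy)-4H-pyran-4-one | O=c1cc(I)oc(-c2ccc(O[Si](C(C)C)(C(C)C)C(C)C)c(OC)c2)c1O[Si](C(C)C)(C(C)C)C(C)C
F2 | step 10 | 3-(benzyloxy)cyclobut-3-ene-1,2-dione | O=C1C=C(OCc2ccccc2)C1=O
F3 | step 10 | 3-(benzyloxy)-4-hydroxy-4-{6-[3-methoxy-4-(triisopropylsilyloxy)phenyl]-4-oxo-5-(triisopropylsilyloxy)-4H-pyran-2-yl}cyclobut-2-en-1-one (racemic) | O=C1C=C(OCc2ccccc2)C1(O)c1cc(=O)c(O[Si](C(C)C)(C(C)C)C(C)C)c(-c2ccc(O[Si](C(C)C)(C(C)C)C(C)C)c(OC)c2)o1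
F4 | step 10 | 3-(benzyloxy)-4-methoxy-4-{6-[3-methoxy-4-(triisopropylsilyloxy)phenyl]-4-oxo-5-(triisopropylsilyloxy)-4H-pyran-2-yl}cyclobut-2-en-1-one (racemic) | O=C1C=C(OCc2ccccc2)C1(OC)c1cc(=O)c(O[Si](C(C)C)(C(C)C)C(C)C)c(-c2ccc(O[Si](C(C)C)(C(C)C)C(C)C)c(OC)c2)o1
F5 | step 10 | 7-(benzyloxy)-5-hydroxy-8-methoxy-2-[3-methoxy-4-(triisopropylsilyloxy)phenyl]-3-(triisopropylsilyloxy)-4H-chromen-4-one | COc1cc(-c2oc3c(OC)c(OCc4ccccc4)cc(O)c3c(=O)c2O[Si](C(C)C)(C(C)C)C(C)C)ccc1O[Si](C(C)C)(C(C)C)C(C)C
F6 | step 10 | 5,7-dihydroxy-8-methoxy-2-[3-methoxy-4-(triisopropylsilyloxy)phenyl]-3-(triisopropylsilyloxy)-4H-chromen-4-one | COc1cc(-c2oc3c(OC)c(O)cc(O)c3c(=O)c2O[Si](C(C)C)(C(C)C)C(C)C)ccc1O[Si](C(C)C)(C(C)C)C(C)C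
F7 | step 9 | 5,8-dihydroxy-2-[3-methoxy-4-(triisopropylsilyloxy)phenyl]-7-(3-methylbut-2-enyloxy)-3-(triisopropylsilyloxy)-4H-chromen-4-one | COc1cc(-c2oc3c(O)c(OCC=C(C)C)cc(O)c3c(=O)c2O[Si](C(C)C)(C(C)C)C(C)C)ccc1O[Si](C(C)C)(C(C)C)C(C)C
A1 | direct plan | 2,4,6-trihydroxybenzaldehyde | O=Cc1c(O)cc(O)cc1O
A2 | direct plan | 2,4,6-trihydroxy-3-methoxybenzaldehyde | O=Cc1c(O)cc(O)c(OC)c1O
A3 | direct plan | 2-formyl-3-hydroxy-4-methoxy-5-(3-methylbut-2-enyloxy)phenyl 4-methylbenzenesulfonate | O=Cc1c(OS(=O)(=O)c2ccc(C)cc2)cc(OCC=C(C)C)c(OC)c1O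
A4 | direct plan | 2,2-dihydroxy-1-(4-hydroxy-3-methoxyphenyl)ethan-1-one | OC(O)C(=O)c1ccc(O)c(OC)c1
A5 | direct plan | 3-hydroxy-2-(4-hydroxy-3-methoxyphenyl)-8-methoxy-7-(3-methylbut-2-enyloxy)-4-oxo-4H-chromen-5-yl 4-methylbenzenesulfonate | COc1cc(-c2oc3c(OC)c(OCC=C(C)C)cc(OS(=O)(=O)c4ccc(C)cc4)c3c(=O)c2O)ccc1O
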